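## Retrosynthetic overview

1. The last step is a global hydrogenolysis: a benzyl ester (ring A acid) and a benzyl ether (ring B phenol) are removed together.
2. Key C–C disconnection: the aryl–CH2 bond of the 3-oxopentyl chain, made from a ring B aryl bromide and the β-carbanion (homoenolate) of pentan-3-one, released from 1-ethylcyclopropanol by palladium-catalysed ring opening.
3. Diaryl ether C–O disconnection: copper-catalysed coupling of a hindered ring A hydroquinone with a symmetric ring B 2,6-dibromobenzoate; the second bromine is kept for the key step.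
4. Ring A comes from olivetolic acid (benzyl ester, 4-O-methylation, Elbs para-hydroxylation); ring B comes from 3,5-dibromophenol (benzylation, lithiation between the bromines, methoxycarbonylation).
5. No ring of the target is built: both benzene rings are bought, and the only ring made is the cyclopropane of 1-ethylcyclopropanol, which is opened again in the key step.

Assumption: the target has no stereocentre or other stereogenic element, so the route delivers the one achiral compound and no stereocontrol is needed.

## Route

Step 1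
Reactants: 1 2,4-dihydroxy-6-pentylbenzoic acid (olivetolic acid)
Product: 2 benzyl 2,4-dihydroxy-6-pentylbenzoate
Conditions: BnBr (1.05 equiv), KHCO3, DMF, rt
Reagents that add atoms: benzyl bromide, BrCc1ccccc1
Why: Carboxylate O-alkylation (SN2); hydrogen carbonate deprotonates only the acid, so both phenols stay free, and room temperature avoids decarboxylation.

Step 2
Reactants: 2 benzyl 2,4-dihydroxy-6-pentylbenzoate
Product: 3 benzyl 2-hydroxy-4-methoxy-6-pentylbenzoate
Conditions: MeI (1.1 equiv), K2CO3, acetone, reflux
Reagents that add atoms: iodomethane, CI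
Why: Williamson ether synthesis; the 2-OH is hydrogen-bonded to the ester carbonyl and unreactive, so only the 4-OH is methylated.

Step 3
Reactants: 3 benzyl 2-hydroxy-4-methoxy-6-pentylbenzoate
Product: 5 benzyl 2,5-dihydroxy-4-methoxy-6-pentylbenzoate, via potassium aryl sulfate 4 (not isolated)
Conditions: K2S2O8, aq KOH, pyridine, 0 °C to rt; then aq HCl, 80 °C
Reagents that add atoms: potassium peroxodisulfate, [K+].[K+].[O-]S(=O)(=O)OOS(=O)(=O)[O-]
Why: Elbs persulfate oxidation; the phenoxide attacks a peroxide oxygen through its only para carbon (C5), and acid then cleaves the S–O bond of sulfate 4, while the doubly ortho-substituted benzyl ester resists hydrolysis.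

Step 4
Reactants: 6 3,5-dibromophenol
Product: 7 1-(benzyloxy)-3,5-dibromobenzene
Conditions: BnBr, K2CO3, DMF, rt
Reagents that add atoms: benzyl bromide, BrCc1ccccc1
Why: Williamson ether synthesis on an acidic, unhindered phenol.

Step 5
Reactants: 7 1-(benzyloxy)-3,5-dibromobenzene
Product: 9 methyl 4-(benzyloxy)-2,6-dibromobenzoate, via aryllithium 8 (not isolated)
Conditions: LiN(iPr)2 (LDA, 1.1 equiv), THF, −78 °C; then cannulate into ClCO2Me, −78 °C to rt
Reagents that add atoms: methyl chloroformate, COC(=O)Cl; lithium diisopropylamide, CC(C)[N-]C(C)C.[Li+] (supplies only the lithium of 8)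
Why: Deprotonative ortho-lithiation at the most acidic C–H, flanked by both bromines (an amide base gives no halogen–metal exchange, and this anion is the thermodynamic one, so no halogen dance), then acylation by the chloroformate; the hindered ester does not add a second aryllithium.

Step 6
Reactants: 10 methyl propanoate
Product: 11 1-ethylcyclopropan-1-ol
Conditions: EtMgBr (2.2 equiv), Ti(OiPr)4 (20 mol %), Et2O, rt; then H2O
Reagents that add atoms: ethylmagnesium bromide, CC[Mg]Br
Why: Kulinkovich cyclopropanation; two ethyl groups on titanium give a titanacyclopropane that acts as a 1,2-dicarbanion towards the ester.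

Step 7
Reactants: 5 benzyl 2,5-dihydroxy-4-methoxy-6-pentylbenzoate; 9 methyl 4-(benzyloxy)-2,6-dibromobenzoate (2 equiv, excess recovered)
Product: 12 benzyl 5-[5-(benzyloxy)-3-bromo-2-(methoxycarbonyl)phenoxy]-2-hydroxy-4-methoxy-6-pentylbenzoate
Conditions: CuI (10 mol %), picolinic acid (20 mol %), K3PO4, degassed DMSO, 90 °C, argon
Reagents that add atoms: none
Why: Ligand-accelerated Ullmann diaryl ether synthesis with monovalent copper; the ortho ester speeds C–Br activation, the chelated 2-OH is a poor nucleophile so the electron-rich 5-OH couples, and the first etherification deactivates the second bromide, which is kept.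

Step 8
Reactants: 12 benzyl 5-[5-(benzyloxy)-3-bromo-2-(methoxycarbonyl)phenoxy]-2-hydroxy-4-methoxy-6-pentylbenzoate; 11 1-ethylcyclopropan-1-ol (2 equiv)
Product: 13 benzyl 5-[5-(benzyloxy)-2-(methoxycarbonyl)-3-(3-oxopentyl)phenoxy]-2-hydroxy-4-methoxy-6-pentylbenzoate
Conditions: Pd(OAc)2 (5 mol %), XPhos (2-dicyclohexylphosphino-2′,4′,6′-triisopropylbiphenyl, 10 mol %), Cs2CO3, toluene, 80 °C
Reagents that add atoms: none
Why: Ring-opening cross-coupling of a cyclopropanol (ketone homoenolate arylation); zerovalent palladium inserts into C–Br, the cyclopropoxide binds and undergoes strain-driven β-carbon elimination to a palladium homoenolate, and the bulky biarylphosphine makes reductive elimination faster than β-hydride elimination.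

Step 9
Reactants: 13 benzyl 5-[5-(benzyloxy)-2-(methoxycarbonyl)-3-(3-oxopentyl)phenoxy]-2-hydroxy-4-methoxy-6-pentylbenzoate
Product: 14 epiphorellic acid 2, 2-hydroxy-5-[5-hydroxy-2-(methoxycarbonyl)-3-(3-oxopentyl)phenoxy]-4-methoxy-6-pentylbenzoic acid
Conditions: H2 (1 atm), 10% Pd/C, EtOAc, rt
Reagents that add atoms: none
Why: Catalytic hydrogenolysis cleaves the benzyl ester and the benzyl ether together, while the dialkyl ketone, the methyl ester, the methyl ether and the diaryl ether are inert under these conditions.

## Compound list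

1 | 2,4-dihydroxy-6-pentylbenzoic acid (olivetolic acid) | CCCCCc1cc(O)cc(O)c1C(=O)O | starting material
2 | benzyl 2,4-dihydroxy-6-pentylbenzoate | CCCCCc1cc(O)cc(O)c1C(=O)OCc1ccccc1 | intermediate
3 | benzyl 2-hydroxy-4-methoxy-6-pentylbenzoate | CCCCCc1cc(OC)cc(O)c1C(=O)OCc1ccccc1 | intermediate
4 | potassium 3-[(benzyloxy)carbonyl]-4-hydroxy-6-methoxy-2-pentylphenyl sulfate | CCCCCc1c(OS(=O)(=O)[O-])c(OC)cc(O)c1C(=O)OCc1ccccc1.[K+] | intermediate
5 | benzyl 2,5-dihydroxy-4-methoxy-6-pentylbenzoate | CCCCCc1c(O)c(OC)cc(O)c1C(=O)OCc1ccccc1 | intermediate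
6 | 3,5-dibromophenol | Oc1cc(Br)cc(Br)c1 | starting material
7 | 1-(benzyloxy)-3,5-dibromobenzene | Brc1cc(Br)cc(OCc2ccccc2)c1 | intermediate
8 | [4-(benzyloxy)-2,6-dibromophenyl]lithium | [Li]c1c(Br)cc(OCc2ccccc2)cc1Br | intermediate
9 | methyl 4-(benzyloxy)-2,6-dibromobenzoate | COC(=O)c1c(Br)cc(OCc2ccccc2)cc1Br | intermediate
10 | methyl propanoate | CCC(=O)OC | starting material
11 | 1-ethylcyclopropan-1-ol | CCC1(O)CC1 | intermediate
12 | benzyl 5-[5-(benzyloxy)-3-bromo-2-(methoxycarbonyl)phenoxy]-2-hydroxy-4-methoxy-6-pentylbenzoate | CCCCCc1c(Oc2cc(OCc3ccccc3)cc(Br)c2C(=O)OC)c(OC)cc(O)c1C(=O)OCc1ccccc1 | intermediate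
13 | benzyl 5-[5-(benzyloxy)-2-(methoxycarbonyl)-3-(3-oxopentyl)phenoxy]-2-hydroxy-4-methoxy-6-pentylbenzoate | CCCCCc1c(Oc2cc(OCc3ccccc3)cc(CCC(=O)CC)c2C(=O)OC)c(OC)cc(O)c1C(=O)OCc1ccccc1 | intermediate
14 | epiphorellic acid 2, 2-hydroxy-5-[5-hydroxy-2-(methoxycarbonyl)-3-(3-oxopentyl)phenoxy]-4-methoxy-6-pentylbenzoic acid | CCCCCc1c(Oc2cc(O)cc(CCC(=O)CC)c2C(=O)OC)c(OC)cc(O)c1C(=O)O | target

## Step count and risks

Total step count: 9. Longest linear sequence: 6 (steps 1, 2, 3, 7, 8, 9).

**Most likely to fail: step 8 (homoenolate arylation on the assembled diaryl ether).** The bromide is hindered and the substrate carries a free phenoxide, so β-hydride elimination of the palladium homoenolate and protodebromination may win. Fallback: make the C–C bond before the C–O bond. It sets out from 9 and comes back at 13. Dibromide 9 (3 equiv) is coupled with 11 under the step 8 conditions to give the mono-coupled methyl 4-(benzyloxy)-2-bromo-6-(3-oxopentyl)benzoate F6. F6 is then joined to 5 with CuI, picolinic acid and K3PO4 in DMSO at 90 °C, which gives 13 directly, and step 9 follows unchanged.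

**Second: step 7 (copper coupling of a hindered hydroquinone).** The risks are reaction at the chelated 2-OH, oxidation of the hydroquinone by copper, and low conversion. Fallback: a copper-free SNAr with a fluoride leaving group. It sets out from 5 and comes back at 12. Purchased 3-bromo-5-fluorophenol F2 is benzylated (BnBr, K2CO3, DMF) to 1-(benzyloxy)-3-bromo-5-fluorobenzene F3. F3 is lithiated with LiN(iPr)2 at −78 °C between fluorine and bromine to [4-(benzyloxy)-2-bromo-6-fluorophenyl]lithium F4, which is quenched with methyl chloroformate to methyl 4-(benzyloxy)-2-bromo-6-fluorobenzoate F5. Phenol 5 and F5 with K2CO3 in DMSO at 100–120 °C give 12; only fluoride is displaced and only the non-chelated phenoxide reacts.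

**Third: step 3 (Elbs oxidation).** Yields are typically modest and the para position is flanked by two substituents. Fallback: a two-stage quinone route. It sets out from 3 and comes back at 5. Phenol 3 is oxidised with (KSO3)2NO (potassium nitrosodisulfonate, Teuber oxidation) in phosphate-buffered aqueous acetone to the para-quinone benzyl 4-methoxy-3,6-dioxo-2-pentylcyclohexa-1,4-diene-1-carboxylate F1. F1 is reduced with Na2S2O4 in EtOAc/water to 5.

## Further compounds

F1 | step 3 | benzyl 4-methoxy-3,6-dioxo-2-pentylcyclohexa-1,4-diene-1-carboxylate | CCCCCC1=C(C(=O)OCc2ccccc2)C(=O)C=C(OC)C1=O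
F2 | step 7 | 3-bromo-5-fluorophenol | Oc1cc(F)cc(Br)c1
F3 | step 7 | 1-(benzyloxy)-3-bromo-5-fluorobenzene | Fc1cc(Br)cc(OCc2ccccc2)c1
F4 | step 7 | [4-(benzyloxy)-2-bromo-6-fluorophenyl]lithium | [Li]c1c(F)cc(OCc2ccccc2)cc1Br
F5 | step 7 | methyl 4-(benzyloxy)-2-bromo-6-fluorobenzoate | COC(=O)c1c(F)cc(OCc2ccccc2)cc1Br
F6 | step 8 | methyl 4-(benzyloxy)-2-bromo-6-(3-oxopentyl)benzoate | CCC(=O)CCc1cc(OCc2ccccc2)cc(Br)c1C(=O)OC
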